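**Plan**

1. The retrosynthesis cuts the γ-lactone (oxolan-2-one ring: O1, C2, C3, C4, C5) at O1–C5 and C3–C4 together. This gives an O1–C2–C3 piece, an (E)-2-iodoalk-2-enoic acid carrying the whole side chain, and a C4–C5 piece, the enol-ether double bond of a 1-silyloxy-4-methylpenta-1,3-diene.
2. The enabling feature is that C5 carries the ring oxygen and a vinyl group ending in CMe2, so C5–CH=CMe2 is a latent allyl unit, and C4 carries oxygen, so C4=C5 is the enol-ether end of a dienol ether. Palladium joins two carbons that are both electrophilic in their precursors (the iodide carbon C3 and the oxygen-bearing C4), and the carboxylate then closes on the allyl terminus C5.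
3. The side chain is cut at the carbinol–CH2 bond (asymmetric propargylation of a C10 enal made from geraniol) and at the alkyne–carboxyl bond; syn-hydrostannation and iodinolysis fix the exocyclic alkene geometry.
4. Forward: geraniol → enal → (R)-homopropargylic alcohol → ynoate → (E)-2-iodo acid; 4-methylpent-2-enal → silyl dienol ether; the annulation forms the only ring; global desilylation ends the route.
5. Stereochemistry: the side-chain carbinol comes from chiral phosphoric acid catalysis, C4 from ligand-controlled insertion, C5 from C4 in the ring closure (trans), and the alkene geometries from geraniol, E-selective allylic oxidation and retentive tin/palladium chemistry.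

Key step: step 10

Remark: the senses of induction of (R)-TRIP in step 4 (Re face of the aldehyde) and of (S)-t-Bu-PHOX in step 10 (Si face of C-1 of the dienol ether) are assumed; if either is opposite, the antipodal catalyst is used.

**Route**

Step 1
Reactants: 1 geraniol
Product: 2 tert-butyl{[(2E)-3,7-dimethylocta-2,6-dien-1-yl]oxy}dimethylsilane
Conditions: TBSCl, imidazole, CH2Cl2, 0 °C to rt
Reagents that add atoms: tert-butyldimethylsilyl chloride, CC(C)(C)[Si](C)(C)Cl
Why: Silyl ether protection of a primary allylic alcohol, which should be quantitative and leaves both alkenes untouched.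

Step 2
Reactants: 2 tert-butyl{[(2E)-3,7-dimethylocta-2,6-dien-1-yl]oxy}dimethylsilane
Product: 3 (2E,6E)-8-[(tert-butyldimethylsilyl)oxy]-2,6-dimethylocta-2,6-dien-1-ol
Conditions: SeO2 (cat.), t-BuOOH, salicylic acid (cat.), CH2Cl2, rt
Reagents that add atoms: tert-butyl hydroperoxide, CC(C)(C)OO (oxygen atom, relayed by catalytic selenium dioxide, O=[Se]=O)
Why: Riley allylic oxidation (ene reaction, then [2,3]-sigmatropic shift) should take place at the E-methyl group of the distal, more electron-rich trisubstituted alkene, so the new 2E geometry follows from the mechanism.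

Step 3
Reactants: 3 (2E,6E)-8-[(tert-butyldimethylsilyl)oxy]-2,6-dimethylocta-2,6-dien-1-ol
Product: 4 (2E,6E)-8-[(tert-butyldimethylsilyl)oxy]-2,6-dimethylocta-2,6-dienal
Conditions: MnO2, CH2Cl2, rt
Reagents that add atoms: none
Why: Allylic alcohol oxidation with MnO2 should stop at the enal without alkene isomerisation and also converge any aldehyde already formed in step 2.

Step 4
Reactants: 4 (2E,6E)-8-[(tert-butyldimethylsilyl)oxy]-2,6-dimethylocta-2,6-dienal
Product: 6 (4R,5E,9E)-11-[(tert-butyldimethylsilyl)oxy]-5,9-dimethylundeca-5,9-dien-1-yn-4-ol, via O-boryl ether 5 (not isolated)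
Conditions: allenylboronic acid pinacol ester, (R)-TRIP (10 mol%), 4 Å MS, toluene, −20 °C; aqueous work-up
Reagents that add atoms: allenylboronic acid pinacol ester, C=C=CB1OC(C)(C)C(C)(C)O1
Why: Chiral phosphoric acid-catalysed propargylation of an aldehyde by an allenylboronate through a closed six-membered SE2′ transition state, in which the catalyst should direct the propargyl group to the Re face and so set the R carbinol.

Step 5
Reactants: 6 (4R,5E,9E)-11-[(tert-butyldimethylsilyl)oxy]-5,9-dimethylundeca-5,9-dien-1-yn-4-ol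
Product: 7 (4R,5E,9E)-4,11-bis[(tert-butyldimethylsilyl)oxy]-5,9-dimethylundeca-5,9-dien-1-yne
Conditions: TBSCl, imidazole, DMF, rt
Reagents that add atoms: tert-butyldimethylsilyl chloride, CC(C)(C)[Si](C)(C)Cl
Why: Silylation of the secondary allylic alcohol, needed so that the later cis-disposed carboxyl group cannot lactonise onto this oxygen; the stereocentre is not touched.

Step 6
Reactants: 7 (4R,5E,9E)-4,11-bis[(tert-butyldimethylsilyl)oxy]-5,9-dimethylundeca-5,9-dien-1-yne
Product: 9 methyl (5R,6E,10E)-5,12-bis[(tert-butyldimethylsilyl)oxy]-6,10-dimethyldodeca-6,10-dien-2-ynoate, via lithium acetylide 8 (not isolated)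
Conditions: n-BuLi, THF, −78 °C; then ClCO2Me, −78 to 0 °C
Reagents that add atoms: methyl chloroformate, COC(=O)Cl; n-butyllithium, CCCC[Li] (lithium in 8 only)
Why: Deprotonation of the terminal alkyne and C-acylation of the acetylide with a chloroformate is the standard route to alk-2-ynoates, and silyl ethers tolerate it.

Step 7
Reactants: 9 methyl (5R,6E,10E)-5,12-bis[(tert-butyldimethylsilyl)oxy]-6,10-dimethyldodeca-6,10-dien-2-ynoate
Product: 11 methyl (2E,5R,6E,10E)-5,12-bis[(tert-butyldimethylsilyl)oxy]-2-iodo-6,10-dimethyldodeca-2,6,10-trienoate, via alkenylstannane 10 (not isolated)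
Conditions: Bu3SnH, Pd(PPh3)4 (2 mol%), THF, 0 °C; then I2, CH2Cl2, 0 °C
Reagents that add atoms: iodine, II; tributyltin hydride, CCCC[SnH](CCCC)CCCC (tin in 10 only)
Why: Palladium-catalysed syn-hydrostannation of an alk-2-ynoate should place tin at C-2 and hydrogen at C-3 on the same side, and iododestannylation with retention then gives the 2-iodoenoate with the chain cis to the ester, the geometry the target's exocyclic alkene needs.

Step 8
Reactants: 11 methyl (2E,5R,6E,10E)-5,12-bis[(tert-butyldimethylsilyl)oxy]-2-iodo-6,10-dimethyldodeca-2,6,10-trienoate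
Product: 13 (2E,5R,6E,10E)-5,12-bis[(tert-butyldimethylsilyl)oxy]-2-iodo-6,10-dimethyldodeca-2,6,10-trienoic acid, via lithium carboxylate 12 (not isolated)
Conditions: LiOH·H2O, THF/H2O, 0 °C to rt; then cold 0.5 M HCl to pH 4
Reagents that add atoms: lithium hydroxide, [Li+].[OH-] (one carboxyl oxygen; lithium in 12 only)
Why: Saponification of a methyl ester, in which the silyl ethers should survive and the alkenyl iodide, whose vinylic hydrogen is cis to iodine, has no anti hydrogen for dehydroiodination.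

Step 9
Reactants: 14 (E)-4-methylpent-2-enal
Product: 15 tert-butyldimethyl{[(1E)-4-methylpenta-1,3-dien-1-yl]oxy}silane
Conditions: TBSOTf, Et3N, Et2O, 0 °C to rt
Reagents that add atoms: tert-butyldimethylsilyl triflate, CC(C)(C)[Si](C)(C)OS(=O)(=O)C(F)(F)F
Why: O-Silylation of the enal and γ-deprotonation of the resulting oxocarbenium ion (vinylogous soft enolisation) should give the silyl dienol ether, with the 1E geometry following from the preferred s-trans enal.

Step 10
Reactants: 13 (2E,5R,6E,10E)-5,12-bis[(tert-butyldimethylsilyl)oxy]-2-iodo-6,10-dimethyldodeca-2,6,10-trienoic acid; 15 tert-butyldimethyl{[(1E)-4-methylpenta-1,3-dien-1-yl]oxy}silane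
Product: 18 (3Z,4S,5R)-4-[(tert-butyldimethylsilyl)oxy]-3-[(3R,4E,8E)-3,10-bis[(tert-butyldimethylsilyl)oxy]-4,8-dimethyldeca-4,8-dien-1-ylidene]-5-(2-methylprop-1-en-1-yl)oxolan-2-one, via silver carboxylate 16 (not isolated), via allylpalladium carboxylate 17 (not isolated)
Conditions: Ag2CO3 (0.6 equiv), THF, rt; then 15 (2.5 equiv), Pd2(dba)3 (2.5 mol%), (S)-t-Bu-PHOX (6 mol%), THF, 50 °C, dark
Reagents that add atoms: none
Why: Proposed new method: zerovalent palladium inserts into the C–I bond of 16 with retention of the alkene geometry, silver removes iodide, the cationic alkenylpalladium adds syn across the enol-ether double bond of 15 with the alkenyl carbon going to the oxygen-bearing C-1, and the carboxylate then attacks the resulting allylpalladium 17 at the allyl terminus next to the new C–C bond, releasing the lactone and zerovalent palladium. The closest known reaction type is the Larock heteroannulation of 1,3-dienes by halides that carry a carboxylic acid, and for the facial control the asymmetric intermolecular Heck reaction of cyclic enol ethers under cationic palladium with phosphinooxazoline ligands; new are the 1-silyloxydiene as acceptor and ligand-controlled insertion within an annulation. The single ring closes as a five-membered lactone by C–O bond formation at the proximal allyl terminus (formal [3+2] annulation), the seven-membered alternative at the CMe2 terminus being hindered and strained. C-4 is set in the insertion by the chiral ligand, which must present the Si face of C-1 of the dienol ether, and C-5 follows from C-4 because the gem-dimethyl terminus lets the allyl complex exchange faces by π-σ-π isomerisation, so that the ring should close through the less crowded arrangement with the silyloxy and 2-methylpropenyl groups trans. The exocyclic Z geometry is that of the alkenyl iodide, carried through with retention. The step needs C-1 regioselectivity (favoured by cationic insertion into an enol ether, by formation of an allyl complex and by the fully substituted C-4 end), capture of the allyl complex faster than β-hydride or β-silyloxy elimination (intramolecular carboxylate, poor silyloxy leaving group), and reaction at the electron-rich enol ether in preference to the trisubstituted alkenes of the side chain.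

Step 11
Reactants: 18 (3Z,4S,5R)-4-[(tert-butyldimethylsilyl)oxy]-3-[(3R,4E,8E)-3,10-bis[(tert-butyldimethylsilyl)oxy]-4,8-dimethyldeca-4,8-dien-1-ylidene]-5-(2-methylprop-1-en-1-yl)oxolan-2-one
Product: 19 (3Z,4S,5R)-3-[(3R,4E,8E)-3,10-dihydroxy-4,8-dimethyldeca-4,8-dien-1-ylidene]-4-hydroxy-5-(2-methylprop-1-en-1-yl)oxolan-2-one
Conditions: HF·pyridine, pyridine, THF, 0 °C to rt
Reagents that add atoms: none
Why: Fluoride-mediated cleavage of the three silyl ethers in a pyridine-buffered medium should leave the allylic lactone C–O bond, the Z alkylidene and all three stereocentres untouched.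

**Compound list**

1 | geraniol | CC(C)=CCC/C(C)=C/CO | starting material
2 | tert-butyl{[(2E)-3,7-dimethylocta-2,6-dien-1-yl]oxy}dimethylsilane | CC(C)=CCC/C(C)=C/CO[Si](C)(C)C(C)(C)C | intermediate
3 | (2E,6E)-8-[(tert-butyldimethylsilyl)oxy]-2,6-dimethylocta-2,6-dien-1-ol | OC/C(C)=C/CC/C(C)=C/CO[Si](C)(C)C(C)(C)C | intermediate
4 | (2E,6E)-8-[(tert-butyldimethylsilyl)oxy]-2,6-dimethylocta-2,6-dienal | O=C/C(C)=C/CC/C(C)=C/CO[Si](C)(C)C(C)(C)C | intermediate
5 | O-pinacolboryl ether of 6 | C#CC[C@@H](OB1OC(C)(C)C(C)(C)O1)/C(C)=C/CC/C(C)=C/CO[Si](C)(C)C(C)(C)C | intermediate (not isolated)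
6 | (4R,5E,9E)-11-[(tert-butyldimethylsilyl)oxy]-5,9-dimethylundeca-5,9-dien-1-yn-4-ol | C#CC[C@@H](O)/C(C)=C/CC/C(C)=C/CO[Si](C)(C)C(C)(C)C | intermediate
7 | (4R,5E,9E)-4,11-bis[(tert-butyldimethylsilyl)oxy]-5,9-dimethylundeca-5,9-dien-1-yne | C#CC[C@@H](O[Si](C)(C)C(C)(C)C)/C(C)=C/CC/C(C)=C/CO[Si](C)(C)C(C)(C)C | intermediate
8 | lithium acetylide of 7 | [Li]C#CC[C@@H](O[Si](C)(C)C(C)(C)C)/C(C)=C/CC/C(C)=C/CO[Si](C)(C)C(C)(C)C | intermediate (not isolated)
9 | methyl (5R,6E,10E)-5,12-bis[(tert-butyldimethylsilyl)oxy]-6,10-dimethyldodeca-6,10-dien-2-ynoate | COC(=O)C#CC[C@@H](O[Si](C)(C)C(C)(C)C)/C(C)=C/CC/C(C)=C/CO[Si](C)(C)C(C)(C)C | intermediate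
10 | methyl (2E,5R,6E,10E)-5,12-bis[(tert-butyldimethylsilyl)oxy]-6,10-dimethyl-2-(tributylstannyl)dodeca-2,6,10-trienoate | COC(=O)/C(=C\C[C@@H](O[Si](C)(C)C(C)(C)C)/C(C)=C/CC/C(C)=C/CO[Si](C)(C)C(C)(C)C)[Sn](CCCC)(CCCC)CCCC | intermediate (not isolated)
11 | methyl (2E,5R,6E,10E)-5,12-bis[(tert-butyldimethylsilyl)oxy]-2-iodo-6,10-dimethyldodeca-2,6,10-trienoate | COC(=O)/C(I)=C\C[C@@H](O[Si](C)(C)C(C)(C)C)/C(C)=C/CC/C(C)=C/CO[Si](C)(C)C(C)(C)C | intermediate
12 | lithium salt of 13 | [Li+].[O-]C(=O)/C(I)=C\C[C@@H](O[Si](C)(C)C(C)(C)C)/C(C)=C/CC/C(C)=C/CO[Si](C)(C)C(C)(C)C | intermediate (not isolated)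
13 | (2E,5R,6E,10E)-5,12-bis[(tert-butyldimethylsilyl)oxy]-2-iodo-6,10-dimethyldodeca-2,6,10-trienoic acid | OC(=O)/C(I)=C\C[C@@H](O[Si](C)(C)C(C)(C)C)/C(C)=C/CC/C(C)=C/CO[Si](C)(C)C(C)(C)C | intermediate
14 | (E)-4-methylpent-2-enal | CC(C)/C=C/C=O | starting material
15 | tert-butyldimethyl{[(1E)-4-methylpenta-1,3-dien-1-yl]oxy}silane | CC(C)=C/C=C/O[Si](C)(C)C(C)(C)C | intermediate
16 | silver salt of 13 | [Ag+].[O-]C(=O)/C(I)=C\C[C@@H](O[Si](C)(C)C(C)(C)C)/C(C)=C/CC/C(C)=C/CO[Si](C)(C)C(C)(C)C | intermediate (not isolated)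
17 | allylpalladium carboxylate from 16 and 15 (drawn σ-bound at C-5 as the six-membered oxapalladacycle, ligand omitted, C-5 not fixed) | CC(C)=CC1[Pd]OC(=O)/C(=C\C[C@@H](O[Si](C)(C)C(C)(C)C)/C(C)=C/CC/C(C)=C/CO[Si](C)(C)C(C)(C)C)[C@@H]1O[Si](C)(C)C(C)(C)C | intermediate (not isolated)
18 | (3Z,4S,5R)-4-[(tert-butyldimethylsilyl)oxy]-3-[(3R,4E,8E)-3,10-bis[(tert-butyldimethylsilyl)oxy]-4,8-dimethyldeca-4,8-dien-1-ylidene]-5-(2-methylprop-1-en-1-yl)oxolan-2-one | CC(C)=C[C@H]1OC(=O)/C(=C\C[C@@H](O[Si](C)(C)C(C)(C)C)/C(C)=C/CC/C(C)=C/CO[Si](C)(C)C(C)(C)C)[C@@H]1O[Si](C)(C)C(C)(C)C | intermediate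
19 | (3Z,4S,5R)-3-[(3R,4E,8E)-3,10-dihydroxy-4,8-dimethyldeca-4,8-dien-1-ylidene]-4-hydroxy-5-(2-methylprop-1-en-1-yl)oxolan-2-one | CC(C)=C[C@H]1OC(=O)/C(=C\C[C@@H](O)/C(C)=C/CC/C(C)=C/CO)[C@@H]1O | target

**Count and risks**

Total step count: 11. Longest linear sequence: 10 steps (steps 1 to 8, 10 and 11).

Step 10 (bears the label). The insertion may take the wrong regiochemistry or show poor facial selectivity, the dienol ether may be lost by protodesilylation, or the allyl complex may eliminate instead of closing. The fallback uses known chemistry, sets out from ynoate 9 and comes back at target 19.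
- Commercial (S)-2,2-dimethyl-1,3-dioxolane-4-carbaldehyde would be taken by Wittig reaction with isopropylidenetriphenylphosphorane to (4R)-2,2-dimethyl-4-(2-methylprop-1-en-1-yl)-1,3-dioxolane F1.
- Aqueous acetic acid would give (2R)-4-methylpent-3-ene-1,2-diol F2, and Et3SiCl with imidazole would give (2R)-4-methyl-1,2-bis(triethylsilyloxy)pent-3-ene F3.
- Swern oxidation, which oxidises a primary triethylsilyl ether directly, would give (2R)-4-methyl-2-(triethylsilyloxy)pent-3-enal F4.
- Syn 1,4-hydroalumination of 9 with i-Bu2AlH and N-methylmorpholine N-oxide in THF would give the α-aluminioacrylate methyl (2E,5R,6E,10E)-5,12-bis[(tert-butyldimethylsilyl)oxy]-2-(diisobutylalumanyl)-6,10-dimethyldodeca-2,6,10-trienoate F5.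
- Felkin–Anh addition of F5 to F4 should give the anti adduct methyl (2Z,5R,6E,10E)-5,12-bis[(tert-butyldimethylsilyl)oxy]-2-[(1S,2R)-1-hydroxy-4-methyl-2-(triethylsilyloxy)pent-3-en-1-yl]-6,10-dimethyldodeca-2,6,10-trienoate F6.
- PPTS in methanol would remove the triethylsilyl group and let the γ-hydroxy ester close to (3Z,4S,5R)-3-[(3R,4E,8E)-3,10-bis[(tert-butyldimethylsilyl)oxy]-4,8-dimethyldeca-4,8-dien-1-ylidene]-4-hydroxy-5-(2-methylprop-1-en-1-yl)oxolan-2-one F7, with the side-chain carbinol still silylated so that only the five-membered lactone can form.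
- HF·pyridine as in step 11 would then give 19.

Step 11. Cleavage of the hindered silyl ether at C-4 may be slow. On long exposure the freed side-chain hydroxyl, which sits cis to the carbonyl, may translactonise to the six-membered lactone, or the allylic C–O bond may ionise. The fallback changes the protecting group at the ring oxygen rather than the cleavage conditions; it sets out from enal 14 (with acid 13) and comes back at 19.
- Et3SiOTf and Et3N would convert 14 into triethyl{[(1E)-4-methylpenta-1,3-dien-1-yl]oxy}silane F8.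
- The annulation of step 10 with 13 would pass through 16 and the triethylsilyl analogue of the allylpalladium carboxylate F9 to (3Z,4S,5R)-3-[(3R,4E,8E)-3,10-bis[(tert-butyldimethylsilyl)oxy]-4,8-dimethyldeca-4,8-dien-1-ylidene]-5-(2-methylprop-1-en-1-yl)-4-[(triethylsilyl)oxy]oxolan-2-one F10.
- The labile triethylsilyl ether and the two remaining silyl ethers (one primary, one secondary allylic) should then fall to a short treatment with HF·pyridine at 0 °C, giving 19.

Step 4. Enantioface discrimination may be insufficient with the α-branched enal, or the acid catalyst may cleave the allylic silyl ether. The fallback sets out from enal 4 and comes back at alcohol 6.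
- Barbier propargylation (Zn, propargyl bromide, THF/aqueous NH4Cl) would give racemic (5E,9E)-11-[(tert-butyldimethylsilyl)oxy]-5,9-dimethylundeca-5,9-dien-1-yn-4-ol F11.
- Sharpless kinetic resolution (Ti(OiPr)4, L-(+)-diisopropyl tartrate, t-BuOOH, 4 Å MS, CH2Cl2, −20 °C) should epoxidise the S enantiomer to (1S)-1-[(2S,3S)-3-{(3E)-5-[(tert-butyldimethylsilyl)oxy]-3-methylpent-3-en-1-yl}-2-methyloxiran-2-yl]but-3-yn-1-ol F12 and leave (R)-alcohol 6, separable by chromatography.

**Further compounds**

F1 | step 10 | (4R)-2,2-dimethyl-4-(2-methylprop-1-en-1-yl)-1,3-dioxolane | CC(C)=C[C@@H]1COC(C)(C)O1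
F2 | step 10 | (2R)-4-methylpent-3-ene-1,2-diol | CC(C)=C[C@@H](O)CO
F3 | step 10 | (2R)-4-methyl-1,2-bis(triethylsilyloxy)pent-3-ene | CC(C)=C[C@@H](O[Si](CC)(CC)CC)CO[Si](CC)(CC)CC
F4 | step 10 | (2R)-4-methyl-2-(triethylsilyloxy)pent-3-enal | CC(C)=C[C@@H](O[Si](CC)(CC)CC)C=O
F5 | step 10 | methyl (2E,5R,6E,10E)-5,12-bis[(tert-butyldimethylsilyl)oxy]-2-(diisobutylalumanyl)-6,10-dimethyldodeca-2,6,10-trienoate | COC(=O)/C(=C\C[C@@H](O[Si](C)(C)C(C)(C)C)/C(C)=C/CC/C(C)=C/CO[Si](C)(C)C(C)(C)C)[Al](CC(C)C)CC(C)C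
F6 | step 10 | methyl (2Z,5R,6E,10E)-5,12-bis[(tert-butyldimethylsilyl)oxy]-2-[(1S,2R)-1-hydroxy-4-methyl-2-(triethylsilyloxy)pent-3-en-1-yl]-6,10-dimethyldodeca-2,6,10-trienoate | COC(=O)/C(=C\C[C@@H](O[Si](C)(C)C(C)(C)C)/C(C)=C/CC/C(C)=C/CO[Si](C)(C)C(C)(C)C)[C@H](O)[C@H](O[Si](CC)(CC)CC)C=C(C)C
F7 | step 10 | (3Z,4S,5R)-3-[(3R,4E,8E)-3,10-bis[(tert-butyldimethylsilyl)oxy]-4,8-dimethyldeca-4,8-dien-1-ylidene]-4-hydroxy-5-(2-methylprop-1-en-1-yl)oxolan-2-one | CC(C)=C[C@H]1OC(=O)/C(=C\C[C@@H](O[Si](C)(C)C(C)(C)C)/C(C)=C/CC/C(C)=C/CO[Si](C)(C)C(C)(C)C)[C@@H]1O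
F8 | step 11 | triethyl{[(1E)-4-methylpenta-1,3-dien-1-yl]oxy}silane | CC(C)=C/C=C/O[Si](CC)(CC)CC
F9 | step 11 | triethylsilyl analogue of allylpalladium carboxylate 17 (drawn σ-bound at C-5, ligand omitted, C-5 not fixed) | CC(C)=CC1[Pd]OC(=O)/C(=C\C[C@@H](O[Si](C)(C)C(C)(C)C)/C(C)=C/CC/C(C)=C/CO[Si](C)(C)C(C)(C)C)[C@@H]1O[Si](CC)(CC)CC
F10 | step 11 | (3Z,4S,5R)-3-[(3R,4E,8E)-3,10-bis[(tert-butyldimethylsilyl)oxy]-4,8-dimethyldeca-4,8-dien-1-ylidene]-5-(2-methylprop-1-en-1-yl)-4-[(triethylsilyl)oxy]oxolan-2-one | CC(C)=C[C@H]1OC(=O)/C(=C\C[C@@H](O[Si](C)(C)C(C)(C)C)/C(C)=C/CC/C(C)=C/CO[Si](C)(C)C(C)(C)C)[C@@H]1O[Si](CC)(CC)CC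
F11 | step 4 | racemic (5E,9E)-11-[(tert-butyldimethylsilyl)oxy]-5,9-dimethylundeca-5,9-dien-1-yn-4-ol | C#CCC(O)/C(C)=C/CC/C(C)=C/CO[Si](C)(C)C(C)(C)C
F12 | step 4 | (1S)-1-[(2S,3S)-3-{(3E)-5-[(tert-butyldimethylsilyl)oxy]-3-methylpent-3-en-1-yl}-2-methyloxiran-2-yl]but-3-yn-1-ol | C#CC[C@H](O)[C@]1(C)O[C@H]1CC/C(C)=C/CO[Si](C)(C)C(C)(C)C
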